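**Assumptions (one line each):** A recombinant type II chalcone isomerase (e.g. *Medicago sativa* CHI, expressed in *E. coli*) is available. The Friedel–Crafts step gives the 2,4-trans isomer as the major product, and the minor cis isomer is separable.

## Retrosynthesis
- Disconnect the C4–aryl bond: myristinin A comes from (2S)-7,4'-di-O-benzylflavan-4-ol (**6**) and 2,4,6-trihydroxydodecanophenone (**9**) by a Friedel–Crafts alkylation through the C4 benzylic cation. Axial attack on the half-chair cation, with the 2-aryl group equatorial, gives the 2,4-trans product.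
- Flavan-4-ol **6** comes from the protected (2S)-flavanone **5**, which comes from (2S)-liquiritigenin (**4**).
- The only ring formed is the pyran ring, and it is formed in the enzymatic step. Chalcone isomerase cyclises achiral isoliquiritigenin (**3**) to **4** and sets C2. Chalcone **3** comes from a Claisen–Schmidt condensation, and **9** from phloroglucinol and lauric acid.
- C4 is set by substrate control from C2 in the Friedel–Crafts step.

## Route

**Step 1**
Reactants: **1** 2',4'-dihydroxyacetophenone; **2** 4-hydroxybenzaldehyde
Product: **3** (E)-isoliquiritigenin, (E)-1-(2,4-dihydroxyphenyl)-3-(4-hydroxyphenyl)prop-2-en-1-one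
Conditions: 50% aq. KOH (~8 equiv), EtOH, rt, 72 h; then 2 M HCl to pH 2; recrystallise (EtOH/H2O)
Reagents that add atoms: none
Why: Claisen–Schmidt (aldol condensation) under strongly basic conditions keeps the chalcone as its phenolate, so premature cyclisation to racemic flavanone is suppressed. Recrystallisation removes any racemic flavanone before the enzymatic step.

**Step 2**
Reactant: **3** isoliquiritigenin
Product: **4** (2S)-liquiritigenin, (S)-7,4'-dihydroxyflavanone
Conditions: chalcone isomerase (EC 5.5.1.6), 50 mM KPi pH 7.0, 5% DMSO, substrate added portionwise to 1 mM, 25 °C, 3 h; extract with EtOAc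
Reagents that add atoms: none (isomerisation)
Why: the enzyme catalyses the intramolecular 6-endo oxa-Michael addition within a chiral active site, forming the pyran ring and setting C2 as (S) with >99% ee from an achiral substrate. The uncatalysed background cyclisation at pH 7 is negligible by comparison.

**Step 3**
Reactant: **4** (2S)-liquiritigenin
Product: **5** (2S)-7,4'-bis(benzyloxy)flavanone
Conditions: BnBr (2.4 equiv), K2CO3 (2.5 equiv), TBAI (5 mol%), acetone, 40 °C, 6 h
Reagents that add atoms: benzyl bromide, BrCc1ccccc1
Why: Williamson etherification of the two phenols. The mild, short conditions leave the C2 stereocentre untouched, and ee is checked by chiral HPLC.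

**Step 4**
Reactant: **5**
Product: **6** (2S)-7,4'-bis(benzyloxy)flavan-4-ol, a mixture of C4 epimers
Conditions: NaBH4 (2 equiv), THF/MeOH 4:1, 0 °C, 1 h; sat. NH4Cl quench; crude used directly
Reagents that add atoms: none (hydride adds only H)
Why: hydride reduction of the aryl ketone. The C4 configuration is irrelevant because C4 is ionised in step 6, and C2 is untouched because no enolisable carbonyl remains.

**Step 5**
Reactants: **7** phloroglucinol; **8** lauric acid (dodecanoic acid)
Product: **9** 2,4,6-trihydroxydodecanophenone
Conditions: BF3·OEt2 (neat, excess), 85 °C, 2 h; aq. NaOAc work-up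
Reagents that add atoms: none (the acyl group comes from reactant **8**; water is lost)
Why: BF3-activated Friedel–Crafts C-acylation (Hoesch-type) of the very electron-rich phloroglucinol. A 1:1 stoichiometry gives the mono-acyl product, whose carbonyl is chelated by the flanking OH groups.

**Step 6**
Reactants: **6** flavan-4-ol (1 equiv); **9** acylphloroglucinol (3 equiv)
Product: **10** (2S,4R)-7,4'-bis(benzyloxy)-4-(3-dodecanoyl-2,4,6-trihydroxyphenyl)flavan
Conditions: Sc(OTf)3 (10 mol%), MeCN, 0 °C → rt, 3 h; chromatography/prep-HPLC to remove the 2,4-cis isomer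
Reagents that add atoms: none (water is lost)
Why: Friedel–Crafts benzylation through the 2,4-dioxygenated C4 cation. The nucleophile attacks axially on the half-chair cation, which has the 2-aryl group equatorial. This chair-like attack gives the 2,4-trans (2S,4R) product with the 4-aryl group axial, and excess **9** suppresses bis-alkylation and oligomerisation.

**Step 7**
Reactant: **10**
Product: **11** (+)-myristinin A
Conditions: H2 (1 atm), 10% Pd/C, EtOAc/EtOH 1:1, rt, 6 h
Reagents that add atoms: none (H2 adds only hydrogen; toluene is lost)
Why: hydrogenolysis of the two aryl benzyl ethers. The chelated aryl ketone, the flavan C–O bond and both stereocentres survive the mild conditions.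

## Compound list
1 | 2',4'-dihydroxyacetophenone | CC(=O)c1ccc(O)cc1O | starting material
2 | 4-hydroxybenzaldehyde | O=Cc1ccc(O)cc1 | starting material
3 | (E)-isoliquiritigenin | O=C(/C=C/c1ccc(O)cc1)c1ccc(O)cc1O | intermediate
4 | (2S)-liquiritigenin | O=C1C[C@@H](c2ccc(O)cc2)Oc2cc(O)ccc21 | intermediate
5 | (2S)-7,4'-bis(benzyloxy)flavanone | O=C1C[C@@H](c2ccc(OCc3ccccc3)cc2)Oc2cc(OCc3ccccc3)ccc21 | intermediate
6 | (2S)-7,4'-bis(benzyloxy)flavan-4-ol (C4 epimers; only C2 defined) | OC1C[C@@H](c2ccc(OCc3ccccc3)cc2)Oc2cc(OCc3ccccc3)ccc21 | intermediate
7 | phloroglucinol | Oc1cc(O)cc(O)c1 | starting material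
8 | lauric acid | CCCCCCCCCCCC(=O)O | starting material
9 | 2,4,6-trihydroxydodecanophenone | CCCCCCCCCCCC(=O)c1c(O)cc(O)cc1O | intermediate
10 | (2S,4R)-7,4'-bis(benzyloxy)-4-aryl-flavan | CCCCCCCCCCCC(=O)c1c(O)cc(O)c([C@@H]2C[C@@H](c3ccc(OCc4ccccc4)cc3)Oc3cc(OCc4ccccc4)ccc32)c1O | intermediate
11 | (+)-myristinin A | CCCCCCCCCCCC(=O)c1c(O)cc(O)c([C@@H]2C[C@@H](c3ccc(O)cc3)Oc3cc(O)ccc32)c1O | target

## Summary
**Total steps:** 7.
**Longest linear sequence:** 6 steps (1 → 2 → 3 → 4 → 6 → 7, starting from **1** and **2**).

**Three steps most likely to fail:**
1. **Step 6 (Friedel–Crafts).** The trans:cis ratio may be poor, or the C2 centre may erode through ring-opening.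
2. **Step 2 (chalcone isomerase).** Substrate solubility, enzyme supply or the equilibrium position may limit the yield.
   - Fallback: replace steps 1–3 with a Rh/chiral-diene-catalysed asymmetric 1,4-arylation of 7-benzyloxychromone with 4-benzyloxyphenylboronic acid, which gives **5** directly.
3. **Step 3 (benzylation).** The base may partly racemise the flavanone at C2.
   - Fallback: change the order. Reduce unprotected **4** at pH 7 with a ketoreductase (NADPH with glucose dehydrogenase recycling) to the flavan-4-ol, then bis-benzylate it. No enolisable carbonyl remains, so C2 cannot racemise, and the product is **6**.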